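**Retrosynthetic overview**

1. The target is (5S,9R,10S,13S)-15-acetoxylabd-7-en-17-oic acid. C17 goes on last: C8–C17 by hydroxycarbonylation of a Δ7 enol triflate, which comes from a 17-nor-8-ketone, an 8(17)-olefin and, before that, an 8α-oxygen function.
2. Key disconnection C12–C13: a primary C12 radical on the decalin adds to C13, the β-carbon of an N-crotonyl pyrazole held on a chiral-at-rhodium Lewis acid, which sets the C13 stereocentre.
3. The radical is released from a (−)-sclareol derivative: C14 and C15 are cleaved off, and the remaining acetyl carbon (the old C13) is tied to O8 as a ketal carrying an N-phthalimidoyloxy group.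
4. Feature that makes the key step possible: C12 is the ring neighbour of that ketal carbon in the temporary tetrahydropyran ring O8–C8–C9–C11–C12–C13(old). An oxyl radical on the ketal carbon cuts exactly this ring bond, frees C12 and turns the ketal carbon into the acetate on O8, the later leaving group for ring B.
5. Ring order: rings A and B with C5, C9 and C10 are taken ready-made from sclareol. The only ring formed is the temporary pyran (step 1), which step 4 opens again.

Key step: step 4

Assumption: the Δ enantiomer of the rhodium Lewis acid is taken to leave open the face of the bound crotonyl unit that gives the 13S adduct; if a trial with a simple primary radical shows the opposite sense, the Λ enantiomer is used and nothing else changes.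

Remark: labdane numbering is used throughout; all compounds belong to the normal series of sclareol (5α-H, 9α-H, 10β-methyl).

**Route**

Step 1
Reactants: 1 (−)-sclareol, (13R)-labd-14-ene-8α,13-diol
Product: 4 sclareol oxide (8α,13-epoxy-14,15-dinorlabd-12-ene), via hydroxy aldehyde 2 (not isolated), via hydroxy ketone 3 (not isolated)
Conditions: OsO4 (cat.), NaIO4 (excess), THF–H2O, rt; then p-TsOH (cat.), toluene, 80 °C
Reagents that add atoms: none
Why: Lemieux–Johnson cleavage removes C15 from the vinyl group, periodate then cuts the tertiary α-hydroxy aldehyde 2 to the C13 methyl ketone 3, and acid-catalysed cyclodehydration of this δ-hydroxy ketone onto the 8α-hydroxyl should give the six-membered cyclic enol ether; C5, C8, C9 and C10 are untouched and the C13 stereocentre of 1 is destroyed on purpose.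

Step 2
Reactants: 4 sclareol oxide; 5 N-hydroxyphthalimide
Product: 6 13-(phthalimidooxy)-8α,13-epoxy-14,15-dinorlabdane (C13 epimers)
Conditions: PPTS (cat.), CH2Cl2, 0 °C to rt
Reagents that add atoms: none
Why: Acid-catalysed Markovnikov addition of the N–OH group to the enol ether (protonation at C12, capture of the C13 oxocarbenium ion), the reaction type by which N-hydroxyphthalimide is added to dihydropyran or 2-methoxypropene; either epimer at the new ketal carbon is acceptable because both give the same oxyl radical in step 4.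

Step 3
Reactants: 7 (E)-but-2-enoyl chloride; 8 3,5-dimethyl-1H-pyrazole
Product: 9 (E)-1-(3,5-dimethylpyrazol-1-yl)but-2-en-1-one
Conditions: Et3N, CH2Cl2, 0 °C
Reagents that add atoms: none
Why: N-acylation of the pyrazole by the acid chloride (Schotten–Baumann-type amide formation) with the (E)-olefin retained.

Step 4
Reactants: 6 13-(phthalimidooxy)-8α,13-epoxy-14,15-dinorlabdane (1 equiv); 9 (E)-1-(3,5-dimethylpyrazol-1-yl)but-2-en-1-one (2 equiv)
Product: 12 (13S)-8α-acetoxy-15-(3,5-dimethylpyrazol-1-yl)labdan-15-one, via oxyl radical 10 (not isolated), via primary C12 radical 11 (not isolated)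
Conditions: Δ-[Rh(tBu-pbt)2(MeCN)2]PF6 (tBu-pbt = cyclometalated 5-tert-butyl-2-phenylbenzothiazole; 8 mol %), fac-Ir(ppy)3 (1 mol %), Hantzsch ester (diethyl 2,6-dimethyl-1,4-dihydropyridine-3,5-dicarboxylate, 1.5 equiv), THF, blue LEDs, rt, degassed
Reagents that add atoms: none
Why: Proposed new method: photoexcited Ir(ppy)3 with the dihydropyridine as terminal reductant transfers one electron to the phthalimide of 6, N–O cleavage gives oxyl radical 10 on the ketal carbon, and its β-scission breaks the ring bond from that carbon to C12, so that the ketal carbon becomes the carbonyl of an acetate on O8 and primary radical 11 is released; 11 adds to the β-carbon of 9, which is bound through N2 and the carbonyl oxygen to the rhodium Lewis acid, and the resulting rhodium enolate radical is reduced and protonated. The closest known reaction types are the reductive generation of oxyl radicals from N-alkoxyphthalimides followed by β-scission or 1,5-hydrogen transfer and Giese addition, the enantioselective Giese addition of photogenerated alkyl radicals to N-acyl pyrazoles on chiral-at-metal rhodium Lewis acids, and the classical iron/copper-induced fragmentation of α-alkoxy hydroperoxides; new is their merger on a ketal-type N-alkoxyphthalimide. No ring is closed: the temporary tetrahydropyran ring (O8, C8, C9, C11, C12 and the ketal carbon) is opened. The new C13 stereocentre (S) is controlled by the metal-centred chirality of the catalyst, which leaves one face of the s-cis crotonyl unit open, while C8 keeps its oxygen and configuration because the C8–O bond is never broken. The step needs β-scission toward C12 and not toward the methyl group, secured because a primary alkyl radical and an ester are formed instead of a methyl radical, and it needs addition of 11 to outrun its reduction by the dihydropyridine, secured by Lewis acid activation and the excess of 9.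

Step 5
Reactants: 12 (13S)-8α-acetoxy-15-(3,5-dimethylpyrazol-1-yl)labdan-15-one
Product: 13 (13S)-labdane-8α,15-diol
Conditions: LiAlH4, THF, 0 °C to rt
Reagents that add atoms: none
Why: Hydride reduction of the activated N-acyl pyrazole to the primary alcohol and reductive cleavage of the tertiary acetate in the same operation; no stereocentre is affected.

Step 6
Reactants: 13 (13S)-labdane-8α,15-diol
Product: 14 (13S)-8α-hydroxylabdan-15-yl acetate
Conditions: Ac2O (1.2 equiv), pyridine, CH2Cl2, 0 °C
Reagents that add atoms: acetic anhydride CC(=O)OC(C)=O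
Why: Chemoselective acylation: the primary C15 hydroxyl is acetylated while the hindered tertiary 8α-hydroxyl should not react without a nucleophilic catalyst.

Step 7
Reactants: 14 (13S)-8α-hydroxylabdan-15-yl acetate
Product: 16 (13S)-labd-8(17)-en-15-yl acetate, via chlorosulfite 15 (not isolated)
Conditions: SOCl2, pyridine, CH2Cl2, −78 °C to −40 °C
Reagents that add atoms: none
Why: Dehydration through the chlorosulfite by base-induced E2 elimination: the equatorial C8–O bond has no antiperiplanar ring hydrogen, so a hydrogen of the C17 methyl is removed and the 8(17)-exocyclic olefin should predominate, the usual outcome for 8α-hydroxylabdanes.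

Step 8
Reactants: 16 (13S)-labd-8(17)-en-15-yl acetate
Product: 18 (13S)-15-acetoxy-17-norlabdan-8-one, via ozonide 17 (not isolated)
Conditions: O3, CH2Cl2, −78 °C; then Me2S, −78 °C to rt
Reagents that add atoms: ozone [O-][O+]=O
Why: Ozonolysis of the 1,1-disubstituted olefin with reductive work-up excises C17 as formaldehyde and leaves the C8 ketone; C9, now α to the carbonyl, carries its side chain equatorial and is already the thermodynamically preferred epimer.

Step 9
Reactants: 18 (13S)-15-acetoxy-17-norlabdan-8-one
Product: 20 (13S)-15-acetoxy-17-norlabd-7-en-8-yl trifluoromethanesulfonate, via lithium enolate 19 (not isolated)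
Conditions: LiN(SiMe3)2 (1.05 equiv), THF, −78 °C; then PhNTf2, −78 °C to 0 °C
Reagents that add atoms: N-phenylbis(trifluoromethanesulfonimide) FC(F)(F)S(=O)(=O)N(c1ccccc1)S(=O)(=O)C(F)(F)F
Why: Kinetic enolisation with a hindered amide base takes a proton from the C7 methylene and not from the hindered C9 methine (and from the ketone ahead of the less acidic acetate), and O-sulfonylation fixes the Δ7 enol triflate.

Step 10
Reactants: 20 (13S)-15-acetoxy-17-norlabd-7-en-8-yl trifluoromethanesulfonate
Product: 21 (5S,9R,10S,13S)-15-acetoxylabd-7-en-17-oic acid (target)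
Conditions: Pd(OAc)2 (5 mol %), dppf (10 mol %), CO (1 atm), i-Pr2NEt, DMF–H2O (10:1), 50 °C
Reagents that add atoms: carbon monoxide [C-]#[O+]; water O
Why: Palladium-catalysed hydroxycarbonylation of the enol triflate (oxidative addition to zerovalent palladium, CO insertion, hydrolysis of the acyl–palladium species) puts C17 back as the carboxylic acid conjugated with C7=C8 under conditions the primary acetate should survive.

**Compound list**

1 | (−)-sclareol, (13R)-labd-14-ene-8α,13-diol | C=C[C@](C)(O)CC[C@H]1[C@](C)(O)CC[C@H]2C(C)(C)CCC[C@]12C | starting material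
2 | (13R)-8α,13-dihydroxy-15-norlabdan-14-al | O=C[C@](C)(O)CC[C@H]1[C@](C)(O)CC[C@H]2C(C)(C)CCC[C@]12C | intermediate
3 | 8α-hydroxy-14,15-dinorlabdan-13-one | CC(=O)CC[C@H]1[C@](C)(O)CC[C@H]2C(C)(C)CCC[C@]12C | intermediate
4 | sclareol oxide, 8α,13-epoxy-14,15-dinorlabd-12-ene | CC3=CC[C@H]1[C@](C)(O3)CC[C@H]2C(C)(C)CCC[C@]12C | intermediate
5 | N-hydroxyphthalimide | O=C1c2ccccc2C(=O)N1O | starting material
6 | 13-(phthalimidooxy)-8α,13-epoxy-14,15-dinorlabdane (C13 epimers) | CC3(ON4C(=O)c5ccccc5C4=O)CC[C@H]1[C@](C)(O3)CC[C@H]2C(C)(C)CCC[C@]12C | intermediate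
7 | (E)-but-2-enoyl chloride | C/C=C/C(Cl)=O | starting material
8 | 3,5-dimethyl-1H-pyrazole | Cc1cc(C)[nH]n1 | starting material
9 | (E)-1-(3,5-dimethylpyrazol-1-yl)but-2-en-1-one | C/C=C/C(=O)n1nc(C)cc1C | intermediate
10 | 8α,13-epoxy-14,15-dinorlabdan-13-yloxyl radical | CC3([O])CC[C@H]1[C@](C)(O3)CC[C@H]2C(C)(C)CCC[C@]12C | intermediate
11 | 8α-acetoxy-13,14,15,16-tetranorlabdan-12-yl radical | [CH2]C[C@H]1[C@](C)(OC(C)=O)CC[C@H]2C(C)(C)CCC[C@]12C | intermediate
12 | (13S)-8α-acetoxy-15-(3,5-dimethylpyrazol-1-yl)labdan-15-one | Cc1cc(C)n(n1)C(=O)C[C@@H](C)CC[C@H]1[C@](C)(OC(C)=O)CC[C@H]2C(C)(C)CCC[C@]12C | intermediate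
13 | (13S)-labdane-8α,15-diol | OCC[C@@H](C)CC[C@H]1[C@](C)(O)CC[C@H]2C(C)(C)CCC[C@]12C | intermediate
14 | (13S)-8α-hydroxylabdan-15-yl acetate | CC(=O)OCC[C@@H](C)CC[C@H]1[C@](C)(O)CC[C@H]2C(C)(C)CCC[C@]12C | intermediate
15 | (13S)-15-acetoxylabdan-8α-yl chlorosulfite | CC(=O)OCC[C@@H](C)CC[C@H]1[C@](C)(OS(Cl)=O)CC[C@H]2C(C)(C)CCC[C@]12C | intermediate
16 | (13S)-labd-8(17)-en-15-yl acetate | CC(=O)OCC[C@@H](C)CC[C@H]1C(=C)CC[C@H]2C(C)(C)CCC[C@]12C | intermediate
17 | ozonide (spiro-1,2,4-trioxolane at C8) of 16 | CC(=O)OCC[C@@H](C)CC[C@H]1C3(OCOO3)CC[C@H]2C(C)(C)CCC[C@]12C | intermediate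
18 | (13S)-15-acetoxy-17-norlabdan-8-one | CC(=O)OCC[C@@H](C)CC[C@H]1C(=O)CC[C@H]2C(C)(C)CCC[C@]12C | intermediate
19 | lithium Δ7-enolate of 18 | CC(=O)OCC[C@@H](C)CC[C@H]1C(O[Li])=CC[C@H]2C(C)(C)CCC[C@]12C | intermediate
20 | (13S)-15-acetoxy-17-norlabd-7-en-8-yl trifluoromethanesulfonate | CC(=O)OCC[C@@H](C)CC[C@H]1C(OS(=O)(=O)C(F)(F)F)=CC[C@H]2C(C)(C)CCC[C@]12C | intermediate
21 | (5S,9R,10S,13S)-15-acetoxylabd-7-en-17-oic acid | CC(=O)OCC[C@@H](C)CC[C@H]1C(C(=O)O)=CC[C@H]2C(C)(C)CCC[C@]12C | target

**Step count and risks**

Total step count: 10. Longest linear sequence: 9 steps (steps 1, 2 and 4 to 10); step 3 is a one-step side branch.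

Steps most likely to fail:

Step 4 (Proposed new method). Radical 11 may be reduced by hydrogen transfer from the dihydropyridine before it adds, the ketal N–O unit may ionise on the Lewis acid before electron transfer, or facial control may be poor for an unstabilised primary radical. The fallback sets out from 4 and returns at 13, using known chemistry only. Ozonolysis of the enol ether (O3, CH2Cl2, −78 °C; Me2S) should give 8α-acetoxy-13,14,15,16-tetranorlabdan-12-al F1, in which the old C13 is already the acetate on O8. NaBH4 gives 8α-acetoxy-13,14,15,16-tetranorlabdan-12-ol F2, and iodine, PPh3 and imidazole give 8α-acetoxy-12-iodo-13,14,15,16-tetranorlabdane F3. C12–C13 is then formed by an auxiliary-controlled, tin-hydride-mediated radical conjugate addition (Bu3SnH, Et3B/O2, Yb(OTf)3, CH2Cl2–THF, −78 °C) of F3 to (S)-3-[(E)-but-2-enoyl]-4-(diphenylmethyl)oxazolidin-2-one. On the chelate model this auxiliary enantiomer shields the face leading to 13R, so the product should be (S)-3-[(13S)-8α-acetoxylabdan-15-oyl]-4-(diphenylmethyl)oxazolidin-2-one F4. LiAlH4 removes auxiliary and acetate and gives 13.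

Step 2. The addition may reverse, with loss of N-hydroxyphthalimide back to the enol ether on work-up or chromatography of the hindered tertiary ketal. The fallback sets out from 4 and returns at 13 without any N-alkoxyphthalimide. H2O2 with a trace of acid adds in the same Markovnikov sense to give 13-hydroperoxy-8α,13-epoxy-14,15-dinorlabdane F5. FeSO4 and Cu(OAc)2 in MeOH (fragmentation of an α-alkoxy hydroperoxide, with copper-mediated oxidation of the C12 radical to the terminal olefin) should give 8α-acetoxy-13,14,15,16-tetranorlabd-11-ene F6. Hydroboration with 9-BBN and B-alkyl Suzuki–Miyaura coupling (Pd(dppf)Cl2, K3PO4) with (E)-3-iodobut-2-en-1-ol forms C12–C13 and gives (13E)-8α-acetoxylabd-13-en-15-ol F7. Hydrogenation with Ru(OAc)2[(R)-BINAP] in MeOH, the geraniol-to-citronellol type, should set 13S and give (13S)-8α-acetoxylabdan-15-ol F8, and LiAlH4 gives 13.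

Step 7. The elimination may be poorly regioselective, giving endocyclic olefin isomers that ozonolysis would cut in the ring. The fallback sets out from 14 and returns at 21 without removing C17. Dehydration followed by iodine-catalysed equilibration in hot toluene is steered to the trisubstituted olefin (13S)-labd-7-en-15-yl acetate F9. Allylic oxidation of the C17 methyl with SeO2 and t-BuOOH should give (13S)-15-acetoxylabd-7-en-17-al F10, and Pinnick oxidation (NaClO2, NaH2PO4, 2-methylbut-2-ene) gives 21.

Further compounds
F1 | step 4 | 8α-acetoxy-13,14,15,16-tetranorlabdan-12-al | O=CC[C@H]1[C@](C)(OC(C)=O)CC[C@H]2C(C)(C)CCC[C@]12C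
F2 | step 4 | 8α-acetoxy-13,14,15,16-tetranorlabdan-12-ol | OCC[C@H]1[C@](C)(OC(C)=O)CC[C@H]2C(C)(C)CCC[C@]12C
F3 | step 4 | 8α-acetoxy-12-iodo-13,14,15,16-tetranorlabdane | ICC[C@H]1[C@](C)(OC(C)=O)CC[C@H]2C(C)(C)CCC[C@]12C
F4 | step 4 | (S)-3-[(13S)-8α-acetoxylabdan-15-oyl]-4-(diphenylmethyl)oxazolidin-2-one | O=C1OC[C@H](C(c2ccccc2)c2ccccc2)N1C(=O)C[C@@H](C)CC[C@H]1[C@](C)(OC(C)=O)CC[C@H]2C(C)(C)CCC[C@]12C
F5 | step 2 | 13-hydroperoxy-8α,13-epoxy-14,15-dinorlabdane | CC3(OO)CC[C@H]1[C@](C)(O3)CC[C@H]2C(C)(C)CCC[C@]12C
F6 | step 2 | 8α-acetoxy-13,14,15,16-tetranorlabd-11-ene | C=C[C@H]1[C@](C)(OC(C)=O)CC[C@H]2C(C)(C)CCC[C@]12C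
F7 | step 2 | (13E)-8α-acetoxylabd-13-en-15-ol | OC/C=C(\C)CC[C@H]1[C@](C)(OC(C)=O)CC[C@H]2C(C)(C)CCC[C@]12C
F8 | step 2 | (13S)-8α-acetoxylabdan-15-ol | OCC[C@@H](C)CC[C@H]1[C@](C)(OC(C)=O)CC[C@H]2C(C)(C)CCC[C@]12C
F9 | step 7 | (13S)-labd-7-en-15-yl acetate | CC(=O)OCC[C@@H](C)CC[C@H]1C(C)=CC[C@H]2C(C)(C)CCC[C@]12C
F10 | step 7 | (13S)-15-acetoxylabd-7-en-17-al | CC(=O)OCC[C@@H](C)CC[C@H]1C(C=O)=CC[C@H]2C(C)(C)CCC[C@]12C
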